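## Retrosynthetic overview

1. **Labels.** Ring A is the benzene ring carrying OMe. The pyran part uses chroman numbers (O1, C2–C4, C4a, C5–C8, C8a). Ca = indane CH2 on C6, Cb = ring-fusion CH next to CMe2, Cc = ring-fusion CH on C5, Cd = CH bearing the catechol, Ce = CMe2.
2. **Feature.** If Ce is read as C=O and the catechol is removed from Cd, the four-membered ring Cb–Cc–Cd–Ce becomes a 3-arylcyclobutanone. It has a mirror plane through Cc and Ce, Cb and Cd are enantiotopic CH2 groups, and Ca is a formyl carbon on the ring-A position (C6) ortho to Cc.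
3. **Late disconnections.** The chromene C3=C4 comes from a C4 ketone carried as a dioxolane. CMe2 comes from spirocyclopropane, then methylene, then the Ce ketone. The Cd–aryl bond comes from Pd enolate arylation with a protected 4-bromocatechol.
4. **Key disconnection Ca–Cb.** A chiral-amine enamine aldol of the achiral keto aldehyde closes the indane ring. The cyclobutanone comes from a C5 styrene and dichloroketene, the styrene from the C5 triflate of a 6-formyl-5-hydroxychromanone, and that from phloroglucinol and 3-methylbut-2-enoic acid.
5. **Ring order.** Pyranone on ring A, then cyclobutanone, then the five-membered indane ring (key step). The pyranone is converted to the 2H-chromene last.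

Key step: step 12

Remark: the sense of induction in step 12 is assigned by analogy with proline-type enamine aldols. L-series catalysts give the (S) α-centre for the priority order C=O > C–O > C > H, so the D-series is taken for Cb = R. Both antipodes are available, so a reversed sense would be met with the L-series.

## Route

Step 1
Reactants: 1 phloroglucinol; 2 3-methylbut-2-enoic acid
Product: 4 5,7-dihydroxy-2,2-dimethylchroman-4-one, via aryl enone 3 (not isolated)
Conditions: MeSO3H/P2O5 (Eaton's reagent), 70 °C
Reagents that add atoms: none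
Why: Friedel–Crafts acylation of the threefold-symmetric triphenol gives aryl enone 3, which closes at once by acid-promoted oxa-Michael addition of an ortho hydroxyl to the β,β-dimethyl enone, so only one regioisomer is possible.

Step 2
Reactants: 4 5,7-dihydroxy-2,2-dimethylchroman-4-one
Product: 5 5-hydroxy-7-methoxy-2,2-dimethylchroman-4-one
Conditions: MeI (1.05 equiv), K2CO3 (1.1 equiv), acetone, rt to 40 °C
Reagents that add atoms: iodomethane, CI
Why: Williamson etherification is selective because the 5-OH is held in a strong hydrogen bond to the C4 carbonyl and stays protonated with one equivalent of weak base, leaving only the 7-phenoxide to be alkylated.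

Step 3
Reactants: 5 5-hydroxy-7-methoxy-2,2-dimethylchroman-4-one
Product: 7 5-hydroxy-7-methoxy-2,2-dimethyl-4-oxochromane-6-carbaldehyde, via salicyl alcohol 6 (not isolated)
Conditions: MgCl2, Et3N, (CH2O)n, MeCN, reflux; 1 M HCl work-up
Reagents that add atoms: paraformaldehyde (as formaldehyde), C=O
Why: Casnati–Skattebøl formylation delivers formaldehyde inside the magnesium phenoxide only ortho to the phenol, C6 is the sole free ortho position (C8 is para), and the first-formed salicyl alcohol 6 is oxidised by a second formaldehyde through an Oppenauer-type hydride transfer.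

Step 4
Reactants: 7 5-hydroxy-7-methoxy-2,2-dimethyl-4-oxochromane-6-carbaldehyde
Product: 8 6-formyl-7-methoxy-2,2-dimethyl-4-oxochroman-5-yl trifluoromethanesulfonate
Conditions: Tf2O, pyridine, CH2Cl2, −10 °C to rt
Reagents that add atoms: triflic anhydride, O=S(=O)(OS(=O)(=O)C(F)(F)F)C(F)(F)F
Why: O-Sulfonylation of the phenol turns C5–O into a cross-coupling handle, and the two flanking carbonyl groups will speed the oxidative addition that follows.

Step 5
Reactants: 8 6-formyl-7-methoxy-2,2-dimethyl-4-oxochroman-5-yl trifluoromethanesulfonate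
Product: 9 7-methoxy-2,2-dimethyl-4-oxo-5-vinylchromane-6-carbaldehyde
Conditions: Bu3SnCH=CH2, Pd(PPh3)4 (5 mol %), LiCl, BHT, 1,4-dioxane, 90 °C
Reagents that add atoms: tributyl(vinyl)stannane, C=C[Sn](CCCC)(CCCC)CCCC
Why: The Stille coupling is neutral and tolerates aldehyde and ketone, chloride assists transmetalation, and the doubly carbonyl-flanked triflate is strongly activated despite its two ortho substituents.

Step 6
Reactants: 9 7-methoxy-2,2-dimethyl-4-oxo-5-vinylchromane-6-carbaldehyde
Product: 10 6-(hydroxymethyl)-7-methoxy-2,2-dimethyl-5-vinylchroman-4-one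
Conditions: NaBH4, THF–MeOH, −40 to −20 °C
Reagents that add atoms: none
Why: Chemoselective borohydride reduction takes the aldehyde over the donor-deactivated C4 ketone, and the alcohol level is chosen as the aldehyde mask because an O,O-acetal at C6 could never be removed beside the far more acid-labile C4 ketal, whereas a 2,4-dialkoxybenzyl-type ether can be returned to the aldehyde oxidatively at neutral pH.

Step 7
Reactants: 10 6-(hydroxymethyl)-7-methoxy-2,2-dimethyl-5-vinylchroman-4-one
Product: 11 6-[(tert-butyldimethylsilyloxy)methyl]-7-methoxy-2,2-dimethyl-5-vinylchroman-4-one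
Conditions: TBSCl, imidazole, CH2Cl2, rt
Reagents that add atoms: tert-butyldimethylsilyl chloride, CC(C)(C)[Si](C)(C)Cl
Why: Standard silylation of the primary alcohol gives an ether that should survive the ketalisation, ketene and zinc steps and still behaves as an electron-rich benzyl ether for oxidative release.

Step 8
Reactants: 11 6-[(tert-butyldimethylsilyloxy)methyl]-7-methoxy-2,2-dimethyl-5-vinylchroman-4-one
Product: 12 6-[(tert-butyldimethylsilyloxy)methyl]-7-methoxy-2,2-dimethyl-5-vinylspiro[chromane-4,2'-[1,3]dioxolane]
Conditions: TMSOCH2CH2OTMS, TMSOTf (5 mol %), CH2Cl2, −78 to −20 °C; pyridine quench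
Reagents that add atoms: 1,2-bis(trimethylsilyloxy)ethane, C[Si](C)(C)OCCO[Si](C)(C)C
Why: Noyori-type aprotic ketalisation is driven irreversibly by formation of hexamethyldisiloxane, which overcomes the poor equilibrium of a donor-conjugated aryl ketone, while catalytic TMSOTf at low temperature should spare the silyl ether and the styrene (meta to both oxygen donors), and C4 is masked here because the later enolate, methylenation and hydrogenation steps would otherwise touch the chromanone.

Step 9
Reactants: 12 6-[(tert-butyldimethylsilyloxy)methyl]-7-methoxy-2,2-dimethyl-5-vinylspiro[chromane-4,2'-[1,3]dioxolane]; 13 trichloroacetyl chloride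
Product: 15 (±)-2,2-dichloro-3-aryl-cyclobutan-1-one (aryl = C5 of the silyl ether ketal), via dichloroketene 14 (not isolated)
Conditions: Zn–Cu, Et2O–DME, slow addition of 13, 35 °C, ultrasound
Reagents that add atoms: none
Why: In this thermal [2+2] ketene–alkene cycloaddition the carbonyl carbon of electrophilic 14 bonds to the terminal CH2 and its CCl2 carbon to the benzylic carbon, giving only the 3-aryl regioisomer, while DME binds ZnCl2 to protect the ketal and the silyl ether.

Step 10
Reactants: 15 (±)-2,2-dichloro-3-aryl-cyclobutan-1-one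
Product: 16 3-{6-[(tert-butyldimethylsilyloxy)methyl]-7-methoxy-2,2-dimethylspiro[chromane-4,2'-[1,3]dioxolan]-5-yl}cyclobutan-1-one (achiral)
Conditions: Zn dust, NH4Cl, MeOH, rt
Reagents that add atoms: none
Why: Zinc reduction of both α-C–Cl bonds through zinc enolates under nearly neutral ammonium chloride buffering removes the only stereocentre and gives the mirror-symmetric cyclobutanone without harming the ketal.

Step 11
Reactants: 16 silyl ether cyclobutanone
Product: 17 7-methoxy-2,2-dimethyl-5-(3-oxocyclobutyl)spiro[chromane-4,2'-[1,3]dioxolane]-6-carbaldehyde (achiral)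
Conditions: DDQ, CH2Cl2–pH 7 phosphate buffer, 0 °C; amine-free neutral silica
Reagents that add atoms: none
Why: DDQ abstracts hydride from the benzylic CH2–O position activated by the ortho methoxy and para ring oxygen (the chemistry of oxidative dimethoxybenzyl ether cleavage) and water desilylates the oxocarbenium ion, so the aldehyde appears at pH 7 with neither acid to cleave the ketal nor base to start a racemic aldol closure.

Step 12
Reactants: 17 7-methoxy-2,2-dimethyl-5-(3-oxocyclobutyl)spiro[chromane-4,2'-[1,3]dioxolane]-6-carbaldehyde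
Product: 19 cis-fused hydroxy-indane cyclobutanone (Ca–Cb bond formed; Ce=O; Cd H2; C4 dioxolane; Ca R; Cb R; Cc S; OH syn to Ce), via cyclobutenyl enamine 18 (not isolated)
Conditions: (R)-N-(phenylsulfonyl)pyrrolidine-2-carboxamide (20 mol %), CH2Cl2 (0.05 M), 0 °C
Reagents that add atoms: none
Why: The pyrrolidine nitrogen condenses with the unhindered, strained cyclobutanone to give enamine 18, its β-carbon Cb adds to the formyl carbon Ca while the acidic acyl sulfonamide N–H hydrogen-bonds the aldehyde oxygen, and hydrolysis of the iminium ion releases 19 and the catalyst. The closest known reactions are the prolinamide-catalysed desymmetrising aldol additions of 3-substituted cyclobutanones to aromatic aldehydes and the proline-catalysed 5-enolexo aldolisations of keto aldehydes, which are combined here. The five-membered indane ring closes in the 5-(enolexo)-exo-trig mode, and because Ca is tied through ring A to Cc it can reach Cb only on the cyclobutane face that carries ring A, so Cb–H and Cc–H must end up cis. Cb (R) and Cc (S) are set together by the catalyst, since with the electrophile fixed on the ring-A face the hydrogen-bond donor can sit on that face in the favoured anti-enamine for only one of the two enantiotopic methylenes, the other requiring the disfavoured syn-enamine. Ca is expected as the epimer with OH syn to Ce (R) from the hydrogen-bonded geometry, but either epimer serves because this centre is erased in step 14. The step needs group selectivity (Cb versus Cd), helped by the bulky peri ketal that turns Cc–H toward C4 so that both methylenes straddle the formyl group, and chemoselectivity, secured because C4 is masked and the aldehyde cannot enolise, while low temperature and prompt acetylation keep the reversible addition under kinetic control.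

Step 13
Reactants: 19 cis-fused hydroxy-indane cyclobutanone
Product: 20 Ca-acetate of 19 (Ca R; Cb R; Cc S)
Conditions: Ac2O, pyridine, DMAP (cat.), CH2Cl2, 0 °C
Reagents that add atoms: acetic anhydride, CC(=O)OC(C)=O
Why: DMAP-catalysed acylation caps the aldol, which blocks retro-aldol racemisation and provides a better leaving group for hydrogenolysis, β-elimination being held back by the strain of a Ca=Cb double bond at the ring fusion.

Step 14
Reactants: 20 Ca-acetate
Product: 21 cis-fused indane cyclobutanone (Ca H2; Ce=O; Cd H2; C4 dioxolane; Cb S; Cc S)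
Conditions: H2 (1 atm), 10 % Pd/C, NaHCO3, EtOAc–EtOH, rt
Reagents that add atoms: none
Why: Catalytic hydrogenolysis cleaves the secondary benzylic C–O bond activated by the ortho and para oxygen donors, bicarbonate takes up the acetic acid to protect the ketal, the hindered quaternary ketal carbon and the aliphatic ketone should not be reduced over Pd at 1 atm, and Cb and Cc are untouched (the descriptor at Cb changes only through priorities).

Step 15
Reactants: 22 4-bromocatechol
Product: 23 4-bromo-1,2-bis(methoxymethoxy)benzene
Conditions: MOMCl, i-Pr2NEt, CH2Cl2, 0 °C to rt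
Reagents that add atoms: chloromethyl methyl ether, COCCl
Why: Base-mediated O-alkylation of both phenols gives acetal ethers stable to strong base, Pd, Ti, zinc carbenoid and hydrogenation and removable later in the same operation as the ketal.

Step 16
Reactants: 21 cis-fused indane cyclobutanone; 23 4-bromo-1,2-bis(methoxymethoxy)benzene
Product: 26 exo-Cd-aryl cyclobutanone (aryl = 3,4-bis(methoxymethoxy)phenyl on the convex face trans to ring A; Cb S; Cc R; Cd R), via lithium enolate 24 (not isolated), via endo-aryl epimer 25 (not isolated)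
Conditions: LiHMDS (2.3 equiv), THF–toluene, −78 °C; 23, Pd2(dba)3 (2.5 mol %), P(t-Bu)3·HBF4 (6 mol %), to 50 °C; aq NH4Cl; then DBU (cat.), CH2Cl2, rt
Reagents that add atoms: none
Why: In this Buchwald–Hartwig–Miura ketone α-arylation kinetic deprotonation occurs at the Cd methylene because an enolate toward the ring-fusion carbon Cb is far more strained, the bulky electron-rich phosphine promotes C–C reductive elimination from the Pd enolate, and DBU converts any endo epimer 25 into the thermodynamic exo isomer, Cb being unable to invert (a trans-fused bicyclo[3.2.0] system is prohibitive) and Cc not being acidic.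

Step 17
Reactants: 26 exo-Cd-aryl cyclobutanone
Product: 27 Ce-methylene compound (Ce=CH2; Cb S; Cc R; Cd S)
Conditions: Cp2TiMe2, toluene, 75 °C, dark
Reagents that add atoms: dimethyltitanocene, C[Ti+2]C.c1cc[cH-]c1.c1cc[cH-]c1
Why: Petasis methylenation runs through the non-basic titanocene methylidene and an oxatitanacyclobutane, so the easily enolised, hindered α-aryl cyclobutanone is olefinated without enolate formation and the ketal and MOM groups are inert.

Step 18
Reactants: 27 Ce-methylene compound
Product: 28 Ce-spirocyclopropane (spiro[2.3]hexane unit; Cb S; Cc R; Cd S)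
Conditions: Et2Zn, CH2I2 (1:2), CH2Cl2, 0 °C to rt
Reagents that add atoms: diiodomethane, ICI
Why: Simmons–Smith cyclopropanation (Furukawa variant) adds CH2 to the only alkene, a strained exocyclic methylene, and creates no stereocentre because the spiro carbon Ce then carries two equivalent CH2 groups.

Step 19
Reactants: 28 Ce-spirocyclopropane
Product: 29 Ce-gem-dimethyl ketal (CMe2 at Ce; C4 dioxolane; two MOM ethers; Cb S; Cc R; Cd S)
Conditions: H2 (3–4 atm), PtO2, EtOAc–AcOH, NaOAc, rt
Reagents that add atoms: none
Why: Hydrogenolysis over Adams catalyst opens a cyclopropane at its least substituted bond, here the CH2–CH2 bond remote from the spiro centre, which turns Ce into CMe2, while cyclobutanes are normally inert under these conditions and the acetate buffer is meant to keep the ketal in place.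

Step 20
Reactants: 29 Ce-gem-dimethyl ketal
Product: 30 catechol chromanone (C4=O; free 3,4-dihydroxyphenyl on Cd; Cb S; Cc R; Cd S)
Conditions: 2 M aq HCl, MeOH–THF, 45 °C, Ar
Reagents that add atoms: water, O
Why: Acid-catalysed hydrolysis and methanolysis remove the dioxolane and both MOM groups in one operation, methanol traps the formaldehyde unit as methylal so that it cannot attack the electron-rich rings, and no stereocentre is acid-labile.

Step 21
Reactants: 30 catechol chromanone
Product: 31 catechol chroman-4-ol (mixture of C4 epimers; Cb S; Cc R; Cd S)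
Conditions: NaBH4 (excess), MeOH–THF, 0 °C to rt, Ar
Reagents that add atoms: none
Why: Borohydride reduction of the now sole carbonyl group gives the 4-chromanol as an inconsequential mixture of C4 epimers, the extra hydride compensating for the acidic catechol protons.

Step 22
Reactants: 31 catechol chroman-4-ol
Product: 32 target CNP0207533.1 (Cb S; Cc R; Cd S)
Conditions: p-TsOH·H2O (5 mol %), THF, 50 °C, Ar
Reagents that add atoms: none
Why: Acid-catalysed E1 dehydration is easy because the C4 cation is stabilised by the ortho ring oxygen and the para methoxy group, loss of a C3 proton gives the conjugated 2,2-dimethyl-2H-chromene, and no other benzylic position carries a leaving group.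

## Compound list

1 | phloroglucinol | Oc1cc(O)cc(O)c1 | starting material
2 | 3-methylbut-2-enoic acid | CC(C)=CC(=O)O | starting material
3 | 3-methyl-1-(2,4,6-trihydroxyphenyl)but-2-en-1-one (not isolated) | CC(C)=CC(=O)c1c(O)cc(O)cc1O | intermediate
4 | 5,7-dihydroxy-2,2-dimethylchroman-4-one | CC1(C)CC(=O)c2c(O)cc(O)cc2O1 | intermediate
5 | 5-hydroxy-7-methoxy-2,2-dimethylchroman-4-one | COc1cc(O)c2C(=O)CC(C)(C)Oc2c1 | intermediate
6 | 5-hydroxy-6-(hydroxymethyl)-7-methoxy-2,2-dimethylchroman-4-one (not isolated) | COc1cc2OC(C)(C)CC(=O)c2c(O)c1CO | intermediate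
7 | 5-hydroxy-7-methoxy-2,2-dimethyl-4-oxochromane-6-carbaldehyde | COc1cc2OC(C)(C)CC(=O)c2c(O)c1C=O | intermediate
8 | 6-formyl-7-methoxy-2,2-dimethyl-4-oxochroman-5-yl triflate | COc1cc2OC(C)(C)CC(=O)c2c(OS(=O)(=O)C(F)(F)F)c1C=O | intermediate
9 | 7-methoxy-2,2-dimethyl-4-oxo-5-vinylchromane-6-carbaldehyde | COc1cc2OC(C)(C)CC(=O)c2c(C=C)c1C=O | intermediate
10 | 6-(hydroxymethyl)-7-methoxy-2,2-dimethyl-5-vinylchroman-4-one | COc1cc2OC(C)(C)CC(=O)c2c(C=C)c1CO | intermediate
11 | 6-[(TBSO)methyl]-7-methoxy-2,2-dimethyl-5-vinylchroman-4-one | COc1cc2OC(C)(C)CC(=O)c2c(C=C)c1CO[Si](C)(C)C(C)(C)C | intermediate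
12 | 6-[(TBSO)methyl]-7-methoxy-2,2-dimethyl-5-vinylspiro[chromane-4,2'-[1,3]dioxolane] | COc1cc2OC(C)(C)CC3(OCCO3)c2c(C=C)c1CO[Si](C)(C)C(C)(C)C | intermediate
13 | trichloroacetyl chloride | ClC(Cl)(Cl)C(Cl)=O | starting material
14 | dichloroketene (not isolated) | ClC(Cl)=C=O | intermediate
15 | (±)-2,2-dichloro-3-aryl-cyclobutanone, racemic | COc1cc2OC(C)(C)CC3(OCCO3)c2c(C4CC(=O)C4(Cl)Cl)c1CO[Si](C)(C)C(C)(C)C | intermediate
16 | 3-aryl-cyclobutanone silyl ether, achiral | COc1cc2OC(C)(C)CC3(OCCO3)c2c(C4CC(=O)C4)c1CO[Si](C)(C)C(C)(C)C | intermediate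
17 | 7-methoxy-2,2-dimethyl-5-(3-oxocyclobutyl)spiro[chromane-4,2'-[1,3]dioxolane]-6-carbaldehyde, achiral key-step precursor | COc1cc2OC(C)(C)CC3(OCCO3)c2c(C4CC(=O)C4)c1C=O | intermediate
18 | cyclobutenyl enamine of 17 with the (R)-catalyst, Cc S (not isolated) | COc1cc2OC(C)(C)CC3(OCCO3)c2c([C@H]4CC(N5CCC[C@@H]5C(=O)NS(=O)(=O)c5ccccc5)=C4)c1C=O | intermediate
19 | cis-fused hydroxy-indane cyclobutanone (Ca R, Cb R, Cc S), key-step product | COc1cc2c(c3c1[C@H](O)[C@H]1[C@@H]3CC1=O)C4(OCCO4)CC(C)(C)O2 | intermediate
20 | Ca-acetate of 19 (Ca R, Cb R, Cc S) | COc1cc2c(c3c1[C@H](OC(C)=O)[C@H]1[C@@H]3CC1=O)C4(OCCO4)CC(C)(C)O2 | intermediate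
21 | cis-fused indane cyclobutanone (Cb S, Cc S) | COc1cc2c(c3c1C[C@H]1[C@@H]3CC1=O)C4(OCCO4)CC(C)(C)O2 | intermediate
22 | 4-bromocatechol | Oc1ccc(Br)cc1O | starting material
23 | 4-bromo-1,2-bis(methoxymethoxy)benzene | COCOc1ccc(Br)cc1OCOC | intermediate
24 | lithium enolate of 21 toward Cd (not isolated) | COc1cc2c(c3c1C[C@H]1[C@@H]3C=C1[O-])C4(OCCO4)CC(C)(C)O2.[Li+] | intermediate
25 | endo-Cd-aryl cyclobutanone (Cb S, Cc R, Cd S) (not isolated) | COc1cc2c(c3c1C[C@H]1[C@@H]3[C@@H](c3ccc(OCOC)c(OCOC)c3)C1=O)C4(OCCO4)CC(C)(C)O2 | intermediate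
26 | exo-Cd-aryl cyclobutanone (Cb S, Cc R, Cd R) | COc1cc2c(c3c1C[C@H]1[C@@H]3[C@H](c3ccc(OCOC)c(OCOC)c3)C1=O)C4(OCCO4)CC(C)(C)O2 | intermediate
27 | Ce-methylene compound (Cb S, Cc R, Cd S) | COc1cc2c(c3c1C[C@H]1[C@@H]3[C@H](c3ccc(OCOC)c(OCOC)c3)C1=C)C4(OCCO4)CC(C)(C)O2 | intermediate
28 | Ce-spirocyclopropane (Cb S, Cc R, Cd S) | COc1cc2c(c3c1C[C@H]1[C@@H]3[C@H](c3ccc(OCOC)c(OCOC)c3)C15CC5)C4(OCCO4)CC(C)(C)O2 | intermediate
29 | Ce-gem-dimethyl ketal (Cb S, Cc R, Cd S) | COc1cc2c(c3c1C[C@H]1[C@@H]3[C@H](c3ccc(OCOC)c(OCOC)c3)C1(C)C)C4(OCCO4)CC(C)(C)O2 | intermediate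
30 | catechol chromanone (Cb S, Cc R, Cd S) | COc1cc2c(c3c1C[C@H]1[C@@H]3[C@H](c3ccc(O)c(O)c3)C1(C)C)C(=O)CC(C)(C)O2 | intermediate
31 | catechol chroman-4-ol, C4 epimers (Cb S, Cc R, Cd S) | COc1cc2c(c3c1C[C@H]1[C@@H]3[C@H](c3ccc(O)c(O)c3)C1(C)C)C(O)CC(C)(C)O2 | intermediate
32 | CNP0207533.1 (Cb S, Cc R, Cd S) | COc1cc2c(c3c1C[C@H]1[C@@H]3[C@H](c3ccc(O)c(O)c3)C1(C)C)C=CC(C)(C)O2 | target

## Step count

Total step count: 22. Longest linear sequence: 21 (steps 1–14 and 16–22; step 15 is the one-step side branch).

## Steps most likely to fail

**Step 12 (key aldol).**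
- The electron-rich, di-ortho-substituted aldehyde is a weak acceptor, so the addition may stall at an unfavourable equilibrium.
- Retro-aldol followed by re-addition may erode the enantiomeric purity.
- Discrimination between the two methylenes may be weaker than in the intermolecular cases, because the electrophile arrives syn to the 3-aryl group.
- The acidic catalyst function may slowly open the ketal.

The fallback forms the same Ca–Cb bond irreversibly with a stoichiometric chiral base. It sets out from 16 and returns at 21, replacing steps 11–14.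
- Buffered TBAF gives the benzylic alcohol F1.
- MsCl, Et3N and LiCl in THF at 0 °C give the benzylic chloride F2, which is used crude.
- F2 is added to lithium bis[(R)-1-phenylethyl]amide with LiCl in THF at −78 °C. Enantioselective deprotonation of 3-substituted cyclobutanones by such amides is established, and the antipode of the amine is taken if the sense is reversed.
- The non-racemic lithium enolate F3 closes by 5-(enolexo)-exo-tet alkylation on the ring-A face to give 21 directly.

**Step 16 (α-arylation).**
- Base- or palladium-induced C–C cleavage of the strained ketone may occur.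
- Self-aldol condensation may compete.
- Reductive elimination at Cd next to the peri ketal may be sluggish.
- A second arylation may follow the first.

The fallback replaces the Pd enolate coupling by aryl transfer from iodine(III), a known arylation of lithium enolates of cyclic ketones. It sets out from 23 and from enolate 24, made from 21 as in step 16, and returns at 26.
- Bromine–lithium exchange on 23 (n-BuLi, −78 °C) and Bu3SnCl give the aryl stannane F4.
- [Hydroxy(tosyloxy)iodo]mesitylene in CH2Cl2 at rt converts F4 into the aryl(mesityl)iodonium tosylate F5.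
- Enolate 24 in THF is treated with F5 in THF–DMF at −45 °C, the hindered mesityl acting as the non-transferred group for a carbon nucleophile.
- The 25/26 mixture is equilibrated with DBU to 26.

**Step 19 (cyclopropane hydrogenolysis).**
- Acid-induced loss of the ketal may be followed by reduction and hydrogenolysis at C4.
- A cyclopropane bond to the spiro carbon, or the doubly benzylic Cc–Cd bond, may open instead.
- Partial saturation of the electron-rich arenes may occur.

The fallback builds the second methyl group by homologation under neutral or basic conditions only. It sets out from 27 and returns at 29, replacing steps 18–19.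
- 9-BBN followed by H2O2/NaOH gives the primary alcohol F6.
- Dess–Martin periodinane with NaHCO3 gives the aldehyde F7.
- KHMDS and MeI give the α-methyl aldehyde F8. The Ce configuration is immaterial throughout.
- Wolff–Kishner reduction (N2H4·H2O, KOH, diethylene glycol, 120 to 200 °C) through the hydrazone F9 turns CHO into CH3 and gives 29.

## Further compounds

F1 | step 12 | 3-[6-(hydroxymethyl)-7-methoxy-2,2-dimethylspiro[chromane-4,2'-[1,3]dioxolan]-5-yl]cyclobutan-1-one | COc1cc2OC(C)(C)CC3(OCCO3)c2c(C4CC(=O)C4)c1CO
F2 | step 12 | 3-[6-(chloromethyl)-7-methoxy-2,2-dimethylspiro[chromane-4,2'-[1,3]dioxolan]-5-yl]cyclobutan-1-one | COc1cc2OC(C)(C)CC3(OCCO3)c2c(C4CC(=O)C4)c1CCl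
F3 | step 12 | lithium enolate of F2 deprotonated at the pro-Cb methylene (Cc S) | COc1cc2OC(C)(C)CC3(OCCO3)c2c([C@H]4CC([O-])=C4)c1CCl.[Li+]
F4 | step 16 | tributyl[3,4-bis(methoxymethoxy)phenyl]stannane | CCCC[Sn](CCCC)(CCCC)c1ccc(OCOC)c(OCOC)c1
F5 | step 16 | [3,4-bis(methoxymethoxy)phenyl](mesityl)iodonium tosylate | COCOc1ccc([I+]c2c(C)cc(C)cc2C)cc1OCOC.Cc1ccc(cc1)S(=O)(=O)[O-]
F6 | step 19 | Ce-hydroxymethyl compound, Ce epimers | COc1cc2c(c3c1C[C@H]1[C@@H]3[C@H](c3ccc(OCOC)c(OCOC)c3)C1CO)C4(OCCO4)CC(C)(C)O2
F7 | step 19 | Ce-carbaldehyde, Ce epimers | COc1cc2c(c3c1C[C@H]1[C@@H]3[C@H](c3ccc(OCOC)c(OCOC)c3)C1C=O)C4(OCCO4)CC(C)(C)O2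
F8 | step 19 | Ce-methyl Ce-carbaldehyde, Ce epimers | COc1cc2c(c3c1C[C@H]1[C@@H]3[C@H](c3ccc(OCOC)c(OCOC)c3)C1(C)C=O)C4(OCCO4)CC(C)(C)O2
F9 | step 19 | hydrazone of F8 | COc1cc2c(c3c1C[C@H]1[C@@H]3[C@H](c3ccc(OCOC)c(OCOC)c3)C1(C)C=NN)C4(OCCO4)CC(C)(C)O2
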